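**Retrosynthetic overview**
- The saturated side chain is cut at C5'–C6': cross-metathesis and hydrogenation join (3S)-3-(hex-5-enyl)-5,7-dimethoxyphthalide with (2S)-dec-9-en-2-ol, which comes from hept-6-enylmagnesium bromide and (S)-propylene oxide.
- The lactone ring comes from the four-membered ketone: oxidative ring expansion (O inserted between C=O and the benzylic carbon) of racemic 8-(hex-5-enyl)-3,5-dimethoxybenzocyclobutenone, run so that it is enantioconvergent and sets C3.
- The four-membered ring comes from an aryne–ketene silyl acetal [2+2]: 3,5-dimethoxybenzyne (from 1-bromo-2,4-dimethoxybenzene, made from resorcinol) plus the acetal obtained from pent-4-enylmagnesium bromide, methyl acrylate and Me3SiCl.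
- Ring order: benzene ring bought (resorcinol), then the cyclobutenone by [2+2], then the five-membered lactone by ring expansion; the chain is completed last.

The bisoxazoline enantiomer that leads to the (S)-lactone in step 5 is assigned by a first run.

**Route**

Step 1
Reactants: 1 resorcinol
Product: 2 1,3-dimethoxybenzene
Conditions: Me2SO4 (2.4 equiv), K2CO3 (3 equiv), acetone, reflux
Reagents that add atoms: dimethyl sulfate, COS(=O)(=O)OC
Why: Twofold Williamson ether synthesis (SN2 O-methylation of the phenoxide); no stereocenter.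

Step 2
Reactants: 2 1,3-dimethoxybenzene
Product: 3 1-bromo-2,4-dimethoxybenzene
Conditions: NBS (1.0 equiv), MeCN, 0 °C → rt
Reagents that add atoms: N-bromosuccinimide, O=C1CCC(=O)N1Br
Why: Electrophilic aromatic bromination goes to C4, para to one methoxy group and ortho to the other, and stops at the monobromide with one equivalent of NBS.

Step 3
Reactants: 4 5-bromopent-1-ene, 5 methyl acrylate
Product: 7 [(1-methoxyocta-1,7-dien-1-yl)oxy]trimethylsilane (E/Z mixture), via pent-4-enylmagnesium bromide 6 (not isolated)
Conditions: Mg, THF, rt; then CuBr·SMe2 (5 mol %), Me3SiCl (2 equiv), HMPA (2 equiv), 5, THF, −78 °C; Et3N/pentane, filtration, distillation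
Reagents that add atoms: chlorotrimethylsilane, C[Si](C)(C)Cl
Why: Copper-catalysed, Me3SiCl-accelerated conjugate addition of the Grignard reagent to the acrylate, with O-silylation of the ester enolate in the flask, gives the ketene silyl acetal in one operation; the E/Z ratio is of no consequence.

Step 4
Reactants: 3 1-bromo-2,4-dimethoxybenzene, 7 [(1-methoxyocta-1,7-dien-1-yl)oxy]trimethylsilane
Product: 10 rac-8-(hex-5-en-1-yl)-3,5-dimethoxybicyclo[4.2.0]octa-1,3,5-trien-7-one, via 3,5-dimethoxybenzyne 8 (not isolated), via silyl methyl ketal 9 (not isolated)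
Conditions: 7 (2 equiv), LiTMP (lithium 2,2,6,6-tetramethylpiperidide, 2.2 equiv), THF, −78 °C → rt; then 1 M aq. HCl, THF, rt
Reagents that add atoms: none
Why: LiTMP removes H-6 of 3 and loss of LiBr gives aryne 8, which is attacked at the carbon remote from the neighbouring methoxy group by the nucleophilic carbon of 7, and the aryl anion formed ortho to OMe closes onto the acetal carbon (stepwise aryne–ketene acetal [2+2] cycloaddition), so the carbonyl ends up next to the methoxy-bearing carbon as the target requires; acid hydrolysis of 9 frees the ketone, and C8 is formed racemic on purpose.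

Step 5
Reactants: 10 rac-8-(hex-5-en-1-yl)-3,5-dimethoxybicyclo[4.2.0]octa-1,3,5-trien-7-one
Product: 13 (3S)-3-(hex-5-en-1-yl)-5,7-dimethoxy-2-benzofuran-1(3H)-one, via perhydrate 11 (not isolated), via benzylic radical 12 (not isolated)
Conditions: Cu(MeCN)4PF6 (10 mol %), t-Bu-Box (2,2'-(propane-2,2-diyl)bis[4-tert-butyl-4,5-dihydro-1,3-oxazole], 12 mol %, using the enantiomer that gives 13), urea·H2O2 (1.5 equiv, in portions), EtOAc, 0 °C
Reagents that add atoms: hydrogen peroxide (used as its urea adduct), OO
Why: Proposed new method: a copper-catalysed, enantioconvergent radical variant of the Baeyer–Villiger ring expansion, in which H2O2 adds to the strained ketone to give perhydrate 11, monovalent copper cleaves the O–O bond by single-electron transfer, and the 1-hydroxyalkoxyl radical undergoes strain-driven β-scission of the C7–C8 bond to the planar secondary benzylic radical 12 bearing an ortho carboxyl group, so both enantiomers of 10 converge on one achiral intermediate; the carboxylate binds the divalent copper–bisoxazoline complex, radical capture gives a six-membered trivalent copper metallacycle, and C–O reductive elimination closes the five-membered lactone, sets C3 under ligand control and returns monovalent copper (net: ketone + H2O2 → lactone + H2O), with regiochemistry fixed by radical stability (benzylic, not aryl) so that aryl migration cannot compete; the closest known reaction types are the iron- or copper-mediated ring opening of cycloalkanone perhydrates to ω-carboxyalkyl radicals, copper/bisoxazoline-catalysed enantioselective radical lactonisation of alkenoic acids by C–O reductive elimination, and the stereospecific polar Baeyer–Villiger oxidation of benzocyclobutenones to phthalides, and what is new is their merger into an enantioconvergent ring expansion of a racemic α-branched benzocyclobutenone.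

Step 6
Reactants: 14 7-bromohept-1-ene, 15 (S)-propylene oxide
Product: 17 (2S)-dec-9-en-2-ol, via hept-6-enylmagnesium bromide 16 (not isolated)
Conditions: Mg, THF; then CuBr·SMe2 (10 mol %), 15, THF, −30 → 0 °C; aqueous work-up
Reagents that add atoms: none
Why: Copper-catalysed SN2 opening of the epoxide by the Grignard reagent at the unsubstituted carbon leaves the C–O stereocenter of (S)-propylene oxide untouched, so the carbinol is (S).

Step 7
Reactants: 13 (3S)-3-(hex-5-en-1-yl)-5,7-dimethoxy-2-benzofuran-1(3H)-one, 17 (2S)-dec-9-en-2-ol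
Product: 19 (3S)-3-[(13S)-13-hydroxytetradecyl]-5,7-dimethoxy-2-benzofuran-1(3H)-one, via metathesis alkene 18 (not isolated)
Conditions: 17 (3 equiv), second-generation Grubbs catalyst ((H2IMes)(PCy3)Cl2Ru=CHPh, 5 mol %), CH2Cl2, 40 °C; then Pd/C (10 wt %), H2 (1 atm), EtOAc added, rt
Reagents that add atoms: none
Why: Olefin cross-metathesis of two unhindered terminal alkenes (excess of the cheap partner 17, ethene lost) is followed in the same flask by heterogeneous hydrogenation of the new double bond; neither stereocenter is touched, so the (3S,13'S) target results.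

**Compound list**
1 | resorcinol | Oc1cccc(O)c1 | starting material
2 | 1,3-dimethoxybenzene | COc1cccc(OC)c1 | intermediate
3 | 1-bromo-2,4-dimethoxybenzene | COc1ccc(Br)c(OC)c1 | intermediate
4 | 5-bromopent-1-ene | C=CCCCBr | starting material
5 | methyl acrylate | C=CC(=O)OC | starting material
6 | pent-4-enylmagnesium bromide | C=CCCC[Mg]Br | intermediate
7 | [(1-methoxyocta-1,7-dien-1-yl)oxy]trimethylsilane (E/Z mixture) | C=CCCCCC=C(OC)O[Si](C)(C)C | intermediate
8 | 3,5-dimethoxybenzyne (1,2-didehydro-3,5-dimethoxybenzene) | COC1=CC(OC)=CC#C1 | intermediate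
9 | 8-(hex-5-en-1-yl)-3,5,7-trimethoxy-7-[(trimethylsilyl)oxy]bicyclo[4.2.0]octa-1,3,5-triene (racemic, diastereomer mixture) | COc1cc(OC)c2c(c1)C(CCCCC=C)C2(OC)O[Si](C)(C)C | intermediate
10 | rac-8-(hex-5-en-1-yl)-3,5-dimethoxybicyclo[4.2.0]octa-1,3,5-trien-7-one | COc1cc(OC)c2c(c1)C(CCCCC=C)C2=O | intermediate
11 | 8-(hex-5-en-1-yl)-7-hydroperoxy-3,5-dimethoxybicyclo[4.2.0]octa-1,3,5-trien-7-ol (racemic) | COc1cc(OC)c2c(c1)C(CCCCC=C)C2(O)OO | intermediate
12 | 1-(2-carboxy-3,5-dimethoxyphenyl)hept-6-en-1-yl radical (copper carboxylate in the flask) | COc1cc(OC)c(C(O)=O)c(c1)[CH]CCCCC=C | intermediate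
13 | (3S)-3-(hex-5-en-1-yl)-5,7-dimethoxy-2-benzofuran-1(3H)-one | COc1cc(OC)c2c(c1)[C@H](CCCCC=C)OC2=O | intermediate
14 | 7-bromohept-1-ene | C=CCCCCCBr | starting material
15 | (S)-propylene oxide ((2S)-2-methyloxirane) | C[C@H]1CO1 | starting material
16 | hept-6-enylmagnesium bromide | C=CCCCCC[Mg]Br | intermediate
17 | (2S)-dec-9-en-2-ol | C=CCCCCCC[C@H](C)O | intermediate
18 | (3S)-3-[(13S)-13-hydroxytetradec-5-en-1-yl]-5,7-dimethoxy-2-benzofuran-1(3H)-one (E/Z mixture, E drawn) | COc1cc(OC)c2c(c1)[C@H](CCCC/C=C/CCCCCC[C@H](C)O)OC2=O | intermediate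
19 | (3S)-3-[(13S)-13-hydroxytetradecyl]-5,7-dimethoxy-2-benzofuran-1(3H)-one | COc1cc(OC)c2c(c1)[C@H](CCCCCCCCCCCC[C@H](C)O)OC2=O | target

**Step count and risks**
Total steps: 7. Longest linear sequence: 5 (steps 1, 2, 4, 5, 7).

Step 5 (the new ring expansion) is the most likely to fail. A copper-assisted polar Baeyer–Villiger background would be stereospecific and give racemic lactone, ligand control may be low, and Fenton-type side reactions are possible. The fallback sets out from 10 and comes back at 13, using known chemistry only. Alkaline hydrogen peroxide (30 % H2O2, NaOH, MeOH–THF, 0 °C, then acid) effects the ordinary Baeyer–Villiger ring expansion of 10, with migration of the sp3 carbon, to racemic 3-(hex-5-en-1-yl)-5,7-dimethoxy-2-benzofuran-1(3H)-one F1. AlMe3-mediated aminolysis with (S)-1-phenylethylamine opens the lactone to two diastereomeric hydroxy amides: 2-[(1S)-1-hydroxyhept-6-en-1-yl]-4,6-dimethoxy-N-[(1S)-1-phenylethyl]benzamide F2 and 2-[(1R)-1-hydroxyhept-6-en-1-yl]-4,6-dimethoxy-N-[(1S)-1-phenylethyl]benzamide F3. They are separated by chromatography or crystallisation, and F2 is relactonised with TsOH in toluene at 80 °C, with the amine expelled and the carbinol configuration retained, to give 13. This is a classical resolution, so at most half of the material is used.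

Step 4 (aryne [2+2]) is second. LiTMP may lithiate 3 between the two methoxy groups instead of next to bromine, so aryne formation needs warming, and the labile silyl acetal 7 may suffer. The fallback sets out from 2 and comes back at 10, changing how the aryne is made. Sterically controlled C–H borylation of 2 at C5 ([Ir(OMe)(cod)]2, 4,4'-di-tert-butyl-2,2'-bipyridine, B2pin2, 80 °C) gives 2-(3,5-dimethoxyphenyl)-4,4,5,5-tetramethyl-1,3,2-dioxaborolane F4. Oxidation (H2O2, NaOH) gives 3,5-dimethoxyphenol F5, and Tf2O/pyridine gives 3,5-dimethoxyphenyl trifluoromethanesulfonate F6. In F6 both positions between OTf and OMe are equivalent and acidic, so LiTMP at −78 °C in the presence of 7 gives the same aryne 8 cleanly by loss of lithium triflate. Trapping to 9 and acid hydrolysis give 10.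

Step 3 (one-pot conjugate addition and silyl trapping) is third. The acrylate may polymerise or undergo 1,2-addition, C-silylation may compete, and the trimethylsilyl acetal may be lost on isolation. The fallback sets out from 3, with tert-butyl acetate and 6-bromohex-1-ene as new inputs, and comes back at 10; it replaces the conjugate addition by enolate alkylation. LiN(i-Pr)2 and tert-butyl acetate in THF at −78 °C, then 6-bromohex-1-ene with DMPU, give tert-butyl oct-7-enoate F7. LiN(i-Pr)2/TBSCl converts it into the robust tert-butyl[(1-tert-butoxyocta-1,7-dien-1-yl)oxy]dimethylsilane F8. The aryne [2+2] with 3 under the step 4 conditions gives 7-tert-butoxy-7-[(tert-butyldimethylsilyl)oxy]-8-(hex-5-en-1-yl)-3,5-dimethoxybicyclo[4.2.0]octa-1,3,5-triene F9, and aq. HF in MeCN hydrolyses it to 10.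

**Further compounds**
F1 | step 5 | rac-3-(hex-5-en-1-yl)-5,7-dimethoxy-2-benzofuran-1(3H)-one | COc1cc(OC)c2c(c1)C(CCCCC=C)OC2=O
F2 | step 5 | 2-[(1S)-1-hydroxyhept-6-en-1-yl]-4,6-dimethoxy-N-[(1S)-1-phenylethyl]benzamide | COc1cc(OC)c(C(=O)N[C@@H](C)c2ccccc2)c(c1)[C@H](CCCCC=C)O
F3 | step 5 | 2-[(1R)-1-hydroxyhept-6-en-1-yl]-4,6-dimethoxy-N-[(1S)-1-phenylethyl]benzamide | COc1cc(OC)c(C(=O)N[C@@H](C)c2ccccc2)c(c1)[C@@H](CCCCC=C)O
F4 | step 4 | 2-(3,5-dimethoxyphenyl)-4,4,5,5-tetramethyl-1,3,2-dioxaborolane | COc1cc(OC)cc(c1)B1OC(C)(C)C(C)(C)O1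
F5 | step 4 | 3,5-dimethoxyphenol | COc1cc(O)cc(OC)c1
F6 | step 4 | 3,5-dimethoxyphenyl trifluoromethanesulfonate | COc1cc(OC)cc(OS(=O)(=O)C(F)(F)F)c1
F7 | step 3 | tert-butyl oct-7-enoate | C=CCCCCCC(=O)OC(C)(C)C
F8 | step 3 | tert-butyl[(1-tert-butoxyocta-1,7-dien-1-yl)oxy]dimethylsilane (E/Z mixture) | C=CCCCCC=C(OC(C)(C)C)O[Si](C)(C)C(C)(C)C
F9 | step 3 | 7-tert-butoxy-7-[(tert-butyldimethylsilyl)oxy]-8-(hex-5-en-1-yl)-3,5-dimethoxybicyclo[4.2.0]octa-1,3,5-triene (racemic) | COc1cc(OC)c2c(c1)C(CCCCC=C)C2(OC(C)(C)C)O[Si](C)(C)C(C)(C)C
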